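**Assumptions (one line):** The target is the 7,4'-dihydroxy-8,3'-diprenyl dihydroflavonol with no 5-OH. Its SMILES gives (2R,3R), which is 2,3-trans. I assume the ortho-C-prenylations in Steps 1 and 2 give useful regioselectivity (about 30–40%) in aqueous base. 4-Hydroxy-3-prenylbenzaldehyde is also catalogue-available. I also assume poly-L-leucine gives the same face selectivity on this chalcone as it does on simple chalcones.

## Retrosynthesis
1. The target comes from acidic removal of two MOM groups from the trans-dihydroflavonol (13).
2. The pyranone ring closes last. A 2'-phenoxide opens a trans α,β-epoxy ketone by 6-exo-tet attack at the benzylic carbon with inversion. This sets C2, and the epoxide α-carbon becomes C3.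
3. The epoxide comes from nucleophilic asymmetric (Juliá–Colonna) epoxidation of a protected chalcone. OsO4 or dioxirane methods would attack the two prenyl alkenes, so they are excluded.
4. The chalcone comes from Claisen–Schmidt condensation of 3-prenylresacetophenone with 4-hydroxy-3-prenylbenzaldehyde, each made by C-prenylation of a commercial phenol.
5. The only new ring is the pyranone, formed in Step 7.

## Forward route

**Step 1**
Reactants: 1 (2',4'-dihydroxyacetophenone), 2 (prenyl bromide)
Product: 3 (1-(2,4-dihydroxy-3-prenylphenyl)ethanone)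
Conditions: KOH, H2O/MeOH, 0 °C to rt
Reagents that add atoms: prenyl bromide, CC(C)=CCBr
Why: The dianion is most nucleophilic at C3, between the two O⁻ groups. Protic solvent favours C-alkylation (ortho-C-prenylation of a phenolate). No stereocenter is formed.

**Step 2**
Reactants: 4 (4-hydroxybenzaldehyde), 2 (prenyl bromide)
Product: 5 (4-hydroxy-3-prenylbenzaldehyde)
Conditions: NaOH, H2O, rt
Reagents that add atoms: prenyl bromide, CC(C)=CCBr
Why: Ortho-C-alkylation of the phenolate in water, where hydrogen bonding to oxygen suppresses O-alkylation. No stereocenter is formed.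

**Step 3**
Reactants: 3 (3-prenylresacetophenone), 5 (4-hydroxy-3-prenylbenzaldehyde)
Product: 6 ((E)-2',4,4'-trihydroxy-3,3'-diprenylchalcone)
Conditions: 50% aq. KOH, EtOH, rt, 48 h; then HCl to pH 4
Reagents that add atoms: none
Why: Claisen–Schmidt aldol condensation. E1cB elimination gives the E enone, and there is no stereocenter. Acidifying to pH 4 limits flavanone formation.

**Step 4**
Reactants: 6
Product: 8 (4,4'-bis-MOM chalcone, 2'-OH free)
Conditions: MOMCl, DIPEA, CH2Cl2, 0 °C to rt
Reagents that add atoms: chloromethyl methyl ether (7), COCCl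
Why: The 4- and 4'-phenols are the more acidic, free OH groups and are alkylated. The 2'-OH is hydrogen-bonded to the carbonyl and is left alone. MOM blocks phenoxide formation, which would deactivate the enone toward nucleophilic epoxidation.

**Step 5**
Reactants: 8
Product: 10 (2'-OTBS, 4,4'-bis-OMOM chalcone)
Conditions: TBSCl, imidazole, DMF, 40 °C
Reagents that add atoms: tert-butyldimethylsilyl chloride (9), CC(C)(C)[Si](C)(C)Cl
Why: The silyl ether masks the 2'-OH so it cannot undergo oxa-Michael or Algar–Flynn–Oyamada-type chemistry. This forces a clean epoxide pathway in Step 6 and allows base-triggered unmasking in Step 7. It is orthogonal to MOM.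

**Step 6**
Reactants: 10
Product: 12 ((αR,βS)-trans-epoxy ketone)
Conditions: poly-L-leucine, urea·H2O2, DBU, THF, rt
Reagents that add atoms: urea hydrogen peroxide (11), NC(N)=O.OO
Why: Juliá–Colonna (Roberts non-aqueous) epoxidation. The helical peptide delivers HOO⁻ to one enone face (conjugate addition, then ring closure), which sets the α-carbon (future C3) as R and the β-carbon as S in a trans epoxide. The nucleophilic peroxide leaves the prenyl alkenes untouched, and MOM and TBS survive.

**Step 7**
Reactants: 12
Product: 13 ((2R,3R)-7,4'-bis-MOM-3-hydroxy-8,3'-diprenylflavanone)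
Conditions: TBAF, THF, 0 °C, 10 min
Reagents that add atoms: none
Why: Fluoride releases the 2'-phenoxide, which attacks the benzylic epoxide carbon by 6-exo-tet SN2. Inversion turns βS into C2-R, and the α-carbon is retained as C3-R, giving the 2,3-trans ring as in the Algar–Flynn–Oyamada manifold. The B-ring oxygen stays protected, so no quinone methide forms and C2 is not racemized.

**Step 8**
Reactants: 13
Product: 14 (3-hydroxyglabrol)
Conditions: 3 M HCl, MeOH/THF (1:1), 40 °C
Reagents that add atoms: none
Why: Acidolysis of the aryl MOM acetals. The dihydroflavonol, the secondary alcohol and the prenyl groups tolerate mild acid. Both stereocenters are untouched, and trans is the thermodynamically preferred arrangement.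

## Compound list
1 | 2',4'-dihydroxyacetophenone | CC(=O)c1ccc(O)cc1O | starting material
2 | prenyl bromide | CC(C)=CCBr | starting material (reagent)
3 | 1-(2,4-dihydroxy-3-prenylphenyl)ethanone | CC(=O)c1ccc(O)c(CC=C(C)C)c1O | intermediate
4 | 4-hydroxybenzaldehyde | O=Cc1ccc(O)cc1 | starting material
5 | 4-hydroxy-3-prenylbenzaldehyde | O=Cc1ccc(O)c(CC=C(C)C)c1 | intermediate
6 | (E)-2',4,4'-trihydroxy-3,3'-diprenylchalcone | CC(C)=CCc1cc(/C=C/C(=O)c2ccc(O)c(CC=C(C)C)c2O)ccc1O | intermediate
7 | chloromethyl methyl ether (MOMCl) | COCCl | starting material (reagent)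
8 | 4,4'-bis-MOM-2'-hydroxy chalcone | CC(C)=CCc1cc(/C=C/C(=O)c2ccc(OCOC)c(CC=C(C)C)c2O)ccc1OCOC | intermediate
9 | TBSCl | CC(C)(C)[Si](C)(C)Cl | starting material (reagent)
10 | 2'-OTBS-4,4'-bis-OMOM chalcone | CC(C)=CCc1cc(/C=C/C(=O)c2ccc(OCOC)c(CC=C(C)C)c2O[Si](C)(C)C(C)(C)C)ccc1OCOC | intermediate
11 | urea hydrogen peroxide | NC(N)=O.OO | starting material (reagent)
12 | (αR,βS)-trans-epoxy ketone | CC(C)=CCc1c(O[Si](C)(C)C(C)(C)C)c(C(=O)[C@@H]2O[C@H]2c2ccc(OCOC)c(CC=C(C)C)c2)ccc1OCOC | intermediate
13 | (2R,3R)-7,4'-bis-MOM-3-hydroxy-8,3'-diprenylflavanone | CC(C)=CCc1cc([C@H]2Oc3c(ccc(OCOC)c3CC=C(C)C)C(=O)[C@@H]2O)ccc1OCOC | intermediate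
14 | 3-hydroxyglabrol | CC(C)=CCc1cc([C@H]2Oc3c(ccc(O)c3CC=C(C)C)C(=O)[C@@H]2O)ccc1O | target

## Totals
Total steps: 8. Longest linear sequence: 7 (Steps 1, 3, 4, 5, 6, 7, 8).

## Three steps most likely to fail
1. **Step 2 (B-ring C-prenylation; Step 1 shares the issue).** A para-formyl phenolate is a poor carbon nucleophile, so O-prenylation and bis-prenylation compete.
   - Fallback: use directed ortho-metalation. Lithiate 4-MOMO-benzaldehyde dimethyl acetal (s-BuLi, TMEDA), add prenyl bromide with CuI, then remove the acetal under mild acid. For Step 1, make 2-prenylresorcinol by lithiating 1,3-bis(MOMO)benzene, then acetylate with BF3·AcOH.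
2. **Step 6 (enantioselective epoxidation).** The bulky 2'-OTBS/3'-prenyl-substituted enone may lower the ee or the conversion, and the enantiomeric sense of poly-L-Leu is assumed.
   - Fallback: use a Lewis-acid peroxide system, La–BINOL–Ph3P=O with cumene hydroperoxide (Shibasaki-type). This is a different mechanism from the helical peptide.
3. **Step 7 (cyclization).** 5-exo attack could give an aurone-type product, or base could epimerize or ring-open the product.
   - Fallback: skip Steps 5–7. Run racemic Algar–Flynn–Oyamada (H2O2, NaOH) on 8 to give trans-13, resolve it by preparative chiral SFC/HPLC to obtain (2R,3R), then carry out Step 8.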